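## Retrosynthetic overview
1. Target ⇒ its C4 silyl ether ⇒ (key step) one-carbon ring expansion of a 1-oxybicyclo[3.1.0]hex-2-ene. Cleaving the internal C1–C5 cyclopropane bond gives the cyclohexenone, and H-atom transfer to the C5 radical sets the cis C4/C5 relation.
2. Bicyclic cyclopropyl ether ⇒ CH2 transfer (C6) to a 2-siloxycyclopentadiene ⇒ copper-catalysed 1,4-addition of a C19 (E)-alkenylalane to a 5-methylidenecyclopentenone (C1′–C2′ bond).
3. Methylidene enone ⇒ (S)-4-hydroxycyclopent-2-enone (source of C4) by silylation, α-iodination/methylation (C2 methyl) and α′-methylenation (C1′).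
4. Alkenylalane ⇒ methylalumination of a C18 trienyne ⇒ acetylide + homofarnesyl iodide ⇒ two iterative Negishi couplings of (E)-2,5-diiodopent-2-ene, starting from homoprenylzinc bromide.
5. Ring order: purchased five-membered ring → fused three-membered ring → six-membered ring, formed when the two merge.

Assumption: the target SMILES is read as (4S,5S), with OH and chain cis. Target locants are used for all intermediates (ring C1 = carbonyl carbon, C4 = carbinol carbon, C5 = chain-bearing carbon; chain C1′–C16′).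
Abbreviations: GG = (2E,6E,10E)-3,7,11,15-tetramethylhexadeca-2,6,10,14-tetraen-1-yl (geranylgeranyl); TBS = tert-butyldimethylsilyl; TMS = trimethylsilyl.

## Route

Step 1
Reactants: 1 pent-3-yn-1-ol
Product: 3 (E)-4-iodopent-3-en-1-ol, via alkenylzirconocene alkoxide 2 (not isolated)
Conditions: Cp2ZrHCl (2.3 equiv), THF, 0 °C to rt; I2, −78 to 0 °C; aq Na2S2O3
Reagents that add atoms: iodine, II
Why: Hydrozirconation–iodination: syn H–Zr addition, equilibrated by excess Cp2ZrHCl, puts Zr on the less hindered methyl-bearing carbon, iodinolysis retains geometry to give the E vinyl iodide, and the minor regioisomer is removed by chromatography.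

Step 2
Reactants: 3 (E)-4-iodopent-3-en-1-ol
Product: 4 (E)-2,5-diiodopent-2-ene
Conditions: I2, PPh3, imidazole, DCM, 0 °C
Reagents that add atoms: iodine, II
Why: Appel iodination displaces the primary oxyphosphonium ion by SN2 and leaves the vinyl iodide and its geometry untouched.

Step 3
Reactants: 5 5-bromo-2-methylpent-2-ene; 4 (E)-2,5-diiodopent-2-ene
Product: 7 (3E)-1-iodo-4,8-dimethylnona-3,7-diene (homogeranyl iodide), via homoprenylzinc bromide 6 (not isolated)
Conditions: 5, Zn dust, I2 (5 mol %), DMA, 80 °C; decant from Zn; 4, Pd(dppf)Cl2 (2 mol %), THF, 23 °C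
Reagents that add atoms: none
Why: Negishi coupling: zerovalent palladium inserts far faster into the C(sp2)–I bond of 4 than into its primary C(sp3)–I bond and couples with retention of geometry, so one E isoprene unit is added and a new alkyl iodide is left for the next round.

Step 4
Reactants: 7 homogeranyl iodide; 4 (E)-2,5-diiodopent-2-ene
Product: 9 (3E,7E)-1-iodo-4,8,12-trimethyltrideca-3,7,11-triene (homofarnesyl iodide), via homogeranylzinc iodide 8 (not isolated)
Conditions: 7, Zn dust, LiCl, THF, 40 °C; decant; 4, Pd(dppf)Cl2 (2 mol %), THF, 23 °C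
Reagents that add atoms: none
Why: A second chemoselective, stereoretentive Negishi coupling of the same kind adds the next E isoprene unit.

Step 5
Reactants: 9 homofarnesyl iodide
Product: 10 (5E,9E)-6,10,14-trimethylpentadeca-5,9,13-trien-1-yne
Conditions: LiC≡CH·H2NCH2CH2NH2, DMSO, 10 °C to rt
Reagents that add atoms: lithium acetylide ethylenediamine complex, [Li]C#C.NCCN
Why: SN2 alkylation of acetylide on a primary iodide in DMSO, where the low temperature keeps E2 elimination to the 1,3-diene minor.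

Step 6
Reactants: 11 (S)-4-hydroxycyclopent-2-en-1-one
Product: 12 (S)-4-(TBSO)cyclopent-2-en-1-one
Conditions: TBSCl, imidazole, DCM, 0 °C to rt
Reagents that add atoms: tert-butyldimethylsilyl chloride, CC(C)(C)[Si](C)(C)Cl
Why: Silyl ether formation leaves C4 untouched and installs the bulky group that later directs the facial selectivity at C5.

Step 7
Reactants: 12 (S)-4-(TBSO)cyclopent-2-en-1-one
Product: 13 (S)-4-(TBSO)-2-iodocyclopent-2-en-1-one
Conditions: I2, pyridine, DCM, 0 °C to rt
Reagents that add atoms: iodine, II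
Why: α-Iodination of an enone by pyridine conjugate addition, iodination of the enolate and elimination, a routine reaction on this substrate class.

Step 8
Reactants: 13 (S)-4-(TBSO)-2-iodocyclopent-2-en-1-one
Product: 14 (S)-4-(TBSO)-2-methylcyclopent-2-en-1-one
Conditions: MeZnCl, Pd(dppf)Cl2 (3 mol %), THF, rt
Reagents that add atoms: methylzinc chloride, C[Zn]Cl
Why: Negishi methylation of an α-iodoenone, in which the mild zinc reagent does not add to the enone or touch C4.

Step 9
Reactants: 14 (S)-4-(TBSO)-2-methylcyclopent-2-en-1-one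
Product: 18 (R)-4-(TBSO)-2-methyl-5-methylidenecyclopent-2-en-1-one, via lithium dienolate 15 (not isolated), via Mannich base 16 (not isolated), via methiodide salt 17 (not isolated)
Conditions: LiN(iPr)2, THF, −78 °C; CH2=NMe2+ I−, −78 to 0 °C; MeI, Et2O, rt; aq NaHCO3/DCM, 0 °C; used at once
Reagents that add atoms: N,N-dimethylmethyleneiminium iodide, C=[N+](C)C.[I-]
Why: Mannich methylenation: C5 is the only kinetically enolisable position, aminomethylation, quaternisation and E1cB loss of NMe3 give the exocyclic enone, and the C4 geometry is unchanged (only the CIP label switches).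

Step 10
Reactants: 10 trienyne; 18 methylidene enone
Product: 20 (5R)-5-(TBSO)-1-GG-3-methyl-2-(TMSO)cyclopenta-1,3-diene, via alkenyl dimethylalane 19 (not isolated)
Conditions: 10, Me3Al, Cp2ZrCl2 (20 mol %), DCM, 0 °C to rt; evaporate excess Me3Al; THF, CuBr·SMe2 (10 mol %), TMSCl, 18, −78 to −30 °C; Et3N, pentane, cold aq NaHCO3; kept at or below 0 °C
Reagents that add atoms: trimethylaluminium, C[Al](C)C; trimethylsilyl chloride, C[Si](C)(C)Cl
Why: Zirconium-catalysed syn methylalumination (Negishi carboalumination) sets the E C2′=C3′ alkene, and the TMSCl-assisted copper-catalysed 1,4-addition attacks the unhindered exocyclic CH2 rather than C3 (flanked by OTBS, α-methyl) to give the tetrasubstituted silyl enol ether regiospecifically.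

Step 11
Reactants: 20 siloxycyclopentadiene
Product: 21 (1S,4R,5S)-4-(TBSO)-5-GG-2-methyl-1-(TMSO)bicyclo[3.1.0]hex-2-ene
Conditions: Et2Zn, CH2I2 (1.1 equiv each), Et2O, −20 to 0 °C
Reagents that add atoms: diiodomethane, ICI
Why: Simmons–Smith cyclopropanation: the electrophilic zinc carbenoid takes the most electron-rich alkene, the siloxy-bearing C1=C5 bond of the 2-siloxydiene, from the face anti to OTBS, and the C1/C5 configuration is erased in the next step.

Step 12
Reactants: 21 bicyclic TMS cyclopropyl ether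
Product: 23 (4S,5S)-4-(TBSO)-5-GG-2-methylcyclohex-2-en-1-one, via bicyclic cyclopropanol 22 (not isolated)
Conditions: [Ir(dF(CF3)ppy)2(dtbbpy)]PF6 (2 mol %), Bu4N[O2P(OBu)2] (20 mol %), 2,4,6-triisopropylbenzenethiol (20 mol %), PhCF3–MeOH 9:1, blue LED (450 nm), 10 °C
Reagents that add atoms: none
Why: Proposed new method: methanolysis of the labile TMS ether releases cyclopropanol 22, whose O–H bond is broken by proton-coupled electron transfer (photoexcited iridium complex as oxidant, dibutyl phosphate as base), the alkoxy radical cleaves the internal C1–C5 bond because this releases the bicyclic strain and gives at once the conjugated enone and a tertiary C5 radical (a primary radical from C1–C6 cleavage can re-add to the carbonyl and funnel to the same radical, a net 1,2-acyl shift), the hindered thiol then transfers H to the C5 face anti to the pseudoaxial C4 OTBS group so that the chain ends cis to oxygen (5S), and the reduced divalent iridium complex returns the thiyl radical to thiol, which makes the five-to-six ring expansion redox-neutral; the closest known reaction types are the FeCl3 (Saegusa) ring expansion of 1-siloxybicyclo[n.1.0]alkanes, the Dowd–Beckwith ring expansion and the photocatalytic PCET ring-opening isomerisation of cycloalkanols, none of them shown on a vinyl-substituted bicyclic cyclopropanol or used to set a stereocentre.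

Step 13
Reactants: 23 TBS ether of the target
Product: 24 (4S,5S)-5-GG-4-hydroxy-2-methylcyclohex-2-en-1-one (target)
Conditions: HF·pyridine, pyridine, THF, 0 °C to rt
Reagents that add atoms: none
Why: Buffered fluoride desilylation cleaves only the Si–O bond, and neither the polyene, the γ-hydroxy enone nor the C4/C5 stereocentres are affected.

## Compound list
1 | pent-3-yn-1-ol | CC#CCCO | starting material
2 | (E)-pent-3-en-1-ol bearing Cp2Zr(Cl) at C4 and at oxygen | C/C(=C\CCO[Zr](Cl)(C1C=CC=C1)C1C=CC=C1)[Zr](Cl)(C1C=CC=C1)C1C=CC=C1 | intermediate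
3 | (E)-4-iodopent-3-en-1-ol | C/C(I)=C\CCO | intermediate
4 | (E)-2,5-diiodopent-2-ene | C/C(I)=C\CCI | intermediate
5 | 5-bromo-2-methylpent-2-ene | CC(C)=CCCBr | starting material
6 | (4-methylpent-3-en-1-yl)zinc bromide | CC(C)=CCC[Zn]Br | intermediate
7 | (3E)-1-iodo-4,8-dimethylnona-3,7-diene | CC(C)=CCC/C(C)=C/CCI | intermediate
8 | [(3E)-4,8-dimethylnona-3,7-dien-1-yl]zinc iodide | CC(C)=CCC/C(C)=C/CC[Zn]I | intermediate
9 | (3E,7E)-1-iodo-4,8,12-trimethyltrideca-3,7,11-triene | CC(C)=CCC/C(C)=C/CC/C(C)=C/CCI | intermediate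
10 | (5E,9E)-6,10,14-trimethylpentadeca-5,9,13-trien-1-yne | CC(C)=CCC/C(C)=C/CC/C(C)=C/CCC#C | intermediate
11 | (S)-4-hydroxycyclopent-2-en-1-one | O=C1C=C[C@@H](O)C1 | starting material
12 | (S)-4-(tert-butyldimethylsilyloxy)cyclopent-2-en-1-one | O=C1C=C[C@@H](O[Si](C)(C)C(C)(C)C)C1 | intermediate
13 | (S)-4-(tert-butyldimethylsilyloxy)-2-iodocyclopent-2-en-1-one | O=C1C(I)=C[C@@H](O[Si](C)(C)C(C)(C)C)C1 | intermediate
14 | (S)-4-(tert-butyldimethylsilyloxy)-2-methylcyclopent-2-en-1-one | O=C1C(C)=C[C@@H](O[Si](C)(C)C(C)(C)C)C1 | intermediate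
15 | lithium (3R)-3-(tert-butyldimethylsilyloxy)-5-methylcyclopenta-1,4-dien-1-olate | [Li]OC1=C[C@H](O[Si](C)(C)C(C)(C)C)C=C1C | intermediate
16 | (4R,5S)-4-(tert-butyldimethylsilyloxy)-5-[(dimethylamino)methyl]-2-methylcyclopent-2-en-1-one (CH2N trans to OTBS) | O=C1C(C)=C[C@@H](O[Si](C)(C)C(C)(C)C)[C@@H]1CN(C)C | intermediate
17 | trimethylammonium iodide of 16 | O=C1C(C)=C[C@@H](O[Si](C)(C)C(C)(C)C)[C@@H]1C[N+](C)(C)C.[I-] | intermediate
18 | (R)-4-(tert-butyldimethylsilyloxy)-2-methyl-5-methylidenecyclopent-2-en-1-one | O=C1C(C)=C[C@@H](O[Si](C)(C)C(C)(C)C)C1=C | intermediate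
19 | dimethyl[(1E,5E,9E)-2,6,10,14-tetramethylpentadeca-1,5,9,13-tetraen-1-yl]alane | CC(C)=CCC/C(C)=C/CC/C(C)=C/CC/C(C)=C/[Al](C)C | intermediate
20 | (5R)-5-(tert-butyldimethylsilyloxy)-1-geranylgeranyl-3-methyl-2-(trimethylsilyloxy)cyclopenta-1,3-diene | CC(C)=CCC/C(C)=C/CC/C(C)=C/CC/C(C)=C/CC1=C(O[Si](C)(C)C)C(C)=C[C@H]1O[Si](C)(C)C(C)(C)C | intermediate
21 | (1S,4R,5S)-4-(tert-butyldimethylsilyloxy)-5-geranylgeranyl-2-methyl-1-(trimethylsilyloxy)bicyclo[3.1.0]hex-2-ene (C6H2 anti to OTBS) | CC(C)=CCC/C(C)=C/CC/C(C)=C/CC/C(C)=C/C[C@@]12C[C@]1(O[Si](C)(C)C)C(C)=C[C@H]2O[Si](C)(C)C(C)(C)C | intermediate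
22 | (1S,4R,5S)-4-(tert-butyldimethylsilyloxy)-5-geranylgeranyl-2-methylbicyclo[3.1.0]hex-2-en-1-ol | CC(C)=CCC/C(C)=C/CC/C(C)=C/CC/C(C)=C/C[C@@]12C[C@]1(O)C(C)=C[C@H]2O[Si](C)(C)C(C)(C)C | intermediate
23 | (4S,5S)-4-(tert-butyldimethylsilyloxy)-5-geranylgeranyl-2-methylcyclohex-2-en-1-one (cis) | CC(C)=CCC/C(C)=C/CC/C(C)=C/CC/C(C)=C/C[C@H]1CC(=O)C(C)=C[C@H]1O[Si](C)(C)C(C)(C)C | intermediate
24 | (4S,5S)-5-geranylgeranyl-4-hydroxy-2-methylcyclohex-2-en-1-one | CC(C)=CCC/C(C)=C/CC/C(C)=C/CC/C(C)=C/C[C@H]1CC(=O)C(C)=C[C@H]1O | target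

## Totals and risks
Total step count: 13. Longest linear sequence: 9 (steps 1, 2, 3, 4, 5, 10, 11, 12, 13).

**Step 12 (new method).**
- Risks: competing external C1–C6 cleavage, modest cis:trans ratio in the H transfer, thiyl-induced E/Z erosion of the chain, and slow in situ methanolysis.
- Fallback (known chemistry): sets out from 21 and comes back at 23.
- FeCl3 (2.2 equiv) in DMF–pyridine at 0 °C (Saegusa oxidative ring expansion) gives the tertiary β-chloro ketone (4R)-4-(TBSO)-5-chloro-5-GG-2-methylcyclohex-2-en-1-one F6 as C5 epimers.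
- This is reduced without purification by Bu3SnH with Et3B/air in toluene at 0 °C. The same C5 radical takes H anti to OTBS and gives 23.

**Step 11.**
- Risks: [1,5]-H shift or dimerisation of the siloxycyclopentadiene 20, and competing cyclopropanation of the four chain alkenes.
- Fallback: sets out from 20 and comes back at 23, bypassing 21 and 22.
- Aqueous formaldehyde with Yb(OTf)3 in THF–water (Mukaiyama aldol hydroxymethylation) gives (4R,5S)-4-(TBSO)-5-GG-5-(hydroxymethyl)-2-methylcyclopent-2-en-1-one F4.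
- I2/PPh3/imidazole converts it into (4R,5S)-4-(TBSO)-5-GG-5-(iodomethyl)-2-methylcyclopent-2-en-1-one F5.
- Slow addition of Bu3SnH/AIBN in refluxing benzene (Dowd–Beckwith ring expansion) then leads through the same C5 radical to 23.

**Step 10.**
- Risks: methyl instead of alkenyl transfer, 1,2-addition, and polymerisation of 18.
- Fallback: sets out from 19 and 15 and comes back at 20. It replaces conjugate addition by enolate allylation.
- Alane 19 is activated with n-BuLi and treated with paraformaldehyde to give (2E,6E,10E)-geranylgeraniol F1.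
- CBr4/PPh3 gives (2E,6E,10E)-geranylgeranyl bromide F2.
- Dienolate 15 (from 14 as in step 9) is alkylated with it in THF–DMPU at −78 °C to give (4R,5S)-4-(TBSO)-5-GG-2-methylcyclopent-2-en-1-one F3 (chain trans to OTBS).
- LiN(iPr)2 followed by TMSCl then gives 20.

## Further compounds
F1 | step 10 | (2E,6E,10E)-geranylgeraniol | CC(C)=CCC/C(C)=C/CC/C(C)=C/CC/C(C)=C/CO
F2 | step 10 | (2E,6E,10E)-geranylgeranyl bromide | CC(C)=CCC/C(C)=C/CC/C(C)=C/CC/C(C)=C/CBr
F3 | step 10 | (4R,5S)-4-(tert-butyldimethylsilyloxy)-5-geranylgeranyl-2-methylcyclopent-2-en-1-one | CC(C)=CCC/C(C)=C/CC/C(C)=C/CC/C(C)=C/C[C@@H]1C(=O)C(C)=C[C@H]1O[Si](C)(C)C(C)(C)C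
F4 | step 11 | (4R,5S)-4-(tert-butyldimethylsilyloxy)-5-geranylgeranyl-5-(hydroxymethyl)-2-methylcyclopent-2-en-1-one | CC(C)=CCC/C(C)=C/CC/C(C)=C/CC/C(C)=C/C[C@@]1(CO)C(=O)C(C)=C[C@H]1O[Si](C)(C)C(C)(C)C
F5 | step 11 | (4R,5S)-4-(tert-butyldimethylsilyloxy)-5-geranylgeranyl-5-(iodomethyl)-2-methylcyclopent-2-en-1-one | CC(C)=CCC/C(C)=C/CC/C(C)=C/CC/C(C)=C/C[C@@]1(CI)C(=O)C(C)=C[C@H]1O[Si](C)(C)C(C)(C)C
F6 | step 12 | (4R)-4-(tert-butyldimethylsilyloxy)-5-chloro-5-geranylgeranyl-2-methylcyclohex-2-en-1-one (C5 epimers) | CC(C)=CCC/C(C)=C/CC/C(C)=C/CC/C(C)=C/CC1(Cl)CC(=O)C(C)=C[C@H]1O[Si](C)(C)C(C)(C)C
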